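**Retrosynthetic overview**
- The Z,Z-diene diester comes from semi-hydrogenation of a diynoate. The ring A ester is cut to the core diol and a diynoic acid built from (S)-pent-1-yn-3-ol, CO2 and hex-2-ynoic acid.
- The isopropylidene enone comes from the trans-decalin-2-one by acetone aldol and dehydration.
- Key step, ring B formed last: iron-hydride hydrogen atom transfer to an exocyclic methylene on ring A gives a tertiary radical that closes 6-endo onto a vinyl ketone (C4a–C4 bond). This creates the methyl-bearing quaternary centre and the trans ring fusion (locants of the naphthalen-2(1H)-one names are used throughout).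
- The radical precursor comes from a ring A aldehyde and lithiated methoxyallene (acryloyl anion equivalent).
- Ring A is formed first, by an enantioselective Diels–Alder reaction of the silyloxydiene from ethyl vinyl ketone with ethyl buta-2,3-dienoate.

Assumption: (S)-pent-1-yn-3-ol is bought enantiopure, and the oxazaborolidinium salt of step 2 is defined as the enantiomer that leaves the Re face at C2 of the allenoate open (one calibration run settles the choice).

**Step 1**
Reactants: 1 pent-1-en-3-one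
Product: 2 (Z)-triisopropyl(penta-1,3-dien-3-yloxy)silane
Conditions: iPr3SiOTf, Et3N, Et2O, 0 °C → rt
Reagents that add atoms: triisopropylsilyl trifluoromethanesulfonate, CC(C)[Si](OS(=O)(=O)C(F)(F)F)(C(C)C)C(C)C
Why: Amine/silyl triflate soft enolisation (silyl enol ether formation) of the ethyl ketone gives the 2-silyloxy diene as the Z enol ether, which puts the methyl group on the outside of the s-cis diene; no stereocentre is formed.

**Step 2**
Reactants: 2 (Z)-triisopropyl(penta-1,3-dien-3-yloxy)silane; 3 ethyl buta-2,3-dienoate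
Product: 4 ethyl (1R,5R)-5-methyl-6-methylidene-4-[(triisopropylsilyl)oxy]cyclohex-3-ene-1-carboxylate
Conditions: 1-(2-methylphenyl)-3,3-diphenyltetrahydro-1H,3H-pyrrolo[1,2-c][1,3,2]oxazaborole·HNTf2 (20 mol %) of the enantiomeric series that gives 4, CH2Cl2, −78 → −40 °C
Reagents that add atoms: none
Why: Proposed new method: the cationic oxazaborolidine binds the ester carbonyl of 3 and activates its conjugated C2=C3 bond for a Diels–Alder reaction in which the silyloxy group makes the methyl-bearing diene terminus the nucleophile that bonds to the electrophilic central allene carbon, the ester lies endo so that it ends up cis to the outside methyl (C1 and C5 of 4), and the catalyst leaves only the Re face of C2 of 3 open, which makes both new centres R; the closest known reactions are oxazaborolidinium-catalysed Diels–Alder additions of 2-silyloxydienes to acrylates and Lewis-acid-promoted cycloadditions of allenic esters at their conjugated double bond.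

**Step 3**
Reactants: 4 ethyl (1R,5R)-5-methyl-6-methylidene-4-[(triisopropylsilyl)oxy]cyclohex-3-ene-1-carboxylate
Product: 6 (1R,2R,4R)-4-(hydroxymethyl)-2-methyl-3-methylidenecyclohexan-1-ol, via keto ester 5 (not isolated)
Conditions: Bu4NF, AcOH, THF, −20 °C; crude, then LiAlH4, THF, −78 → 0 °C
Reagents that add atoms: none
Why: Buffered fluoride cleaves the silyl enol ether without moving the exocyclic alkene into conjugation or epimerising the α-methyl centre, and LiAlH4 reduction then converts the ester into the primary alcohol and, by axial hydride attack on the chair that carries both substituents equatorial, the ketone into the equatorial alcohol trans to the methyl group (C1 of 6, R).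

**Step 4**
Reactants: 6 (1R,2R,4R)-4-(hydroxymethyl)-2-methyl-3-methylidenecyclohexan-1-ol
Product: 7 (1R,3R,4R)-4-hydroxy-3-methyl-2-methylidenecyclohexane-1-carbaldehyde
Conditions: 2,2,6,6-tetramethylpiperidin-1-oxyl (10 mol %), PhI(OAc)2, CH2Cl2, rt
Reagents that add atoms: none
Why: Oxoammonium oxidation (TEMPO/PhI(OAc)2) is selective for the primary over the secondary alcohol and mild enough to leave the epimerisable β,γ-unsaturated aldehyde intact; no stereocentre is formed.

**Step 5**
Reactants: 7 (1R,3R,4R)-4-hydroxy-3-methyl-2-methylidenecyclohexane-1-carbaldehyde; 8 methoxyallene (1-methoxypropa-1,2-diene)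
Product: 12 (1S)-1-[(tert-butyldimethylsilyl)oxy]-1-[(1R,3R,4R)-4-[(tert-butyldimethylsilyl)oxy]-3-methyl-2-methylidenecyclohexyl]but-3-en-2-one, via 1-lithio-1-methoxyallene 9 (not isolated), via dilithium dialkoxide 10 (not isolated), via bis-silyl allenyl ether 11 (not isolated)
Conditions: 8 (3 equiv), n-BuLi, THF, −40 °C; 7, −78 °C; tBuMe2SiOTf, −78 → 0 °C; 1 M aq H2SO4, 0 °C
Reagents that add atoms: tert-butyldimethylsilyl trifluoromethanesulfonate, CC(C)(C)[Si](C)(C)OS(=O)(=O)C(F)(F)F; water, O
Why: Lithiated methoxyallene acts as an acryloyl anion equivalent: its Felkin–Anh 1,2-addition to the aldehyde, in which the methylidene-bearing ring carbon is the large group anti to the nucleophile, sets the carbinol centre as S (the minor epimer is removed by chromatography), both lithium alkoxides are silylated in the same flask, and dilute acid hydrolyses the allenyl enol ether to the vinyl ketone.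

**Step 6 (key step)**
Reactants: 12 (1S)-1-[(tert-butyldimethylsilyl)oxy]-1-[(1R,3R,4R)-4-[(tert-butyldimethylsilyl)oxy]-3-methyl-2-methylidenecyclohexyl]but-3-en-2-one
Product: 13 (1S,4aR,5R,6R,8aR)-1,6-bis[(tert-butyldimethylsilyl)oxy]-4a,5-dimethyloctahydronaphthalen-2(1H)-one
Conditions: Fe(acac)3 (30 mol %), PhSiH3, EtOH/(CH2OH)2, 60 °C
Reagents that add atoms: none
Why: Metal-hydride hydrogen atom transfer from the iron hydride to the 1,1-disubstituted alkene gives the tertiary ring radical and the new methyl group, and this nucleophilic radical adds 6-endo-trig to the terminal carbon of the vinyl ketone (Giese-type cyclisation forming C4a–C4) through a chair transition state in which the tether and its silyloxy group are equatorial and the small methyl group becomes axial, which gives the trans ring fusion and the R quaternary centre C4a before the α-keto radical is reduced and protonated.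

**Step 7**
Reactants: 13 (1S,4aR,5R,6R,8aR)-1,6-bis[(tert-butyldimethylsilyl)oxy]-4a,5-dimethyloctahydronaphthalen-2(1H)-one; 14 acetone
Product: 16 (1S,4aR,5R,6R,8aR)-1,6-bis[(tert-butyldimethylsilyl)oxy]-3-(2-hydroxypropan-2-yl)-4a,5-dimethyloctahydronaphthalen-2(1H)-one (both C3 epimers), via lithium enolate 15 (not isolated)
Conditions: LiN(iPr)2, THF, −78 °C; 14, −78 °C, 10 min; AcOH
Reagents that add atoms: none
Why: Kinetic deprotonation takes place at the C3 methylene and not at the silyloxy-bearing C1, and the lithium enolate adds to acetone in an aldol reaction that is quenched cold before retro-aldol can set in; the new C3 centre is formed as a mixture that does not matter because it is removed in step 8.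

**Step 8**
Reactants: 16 (1S,4aR,5R,6R,8aR)-1,6-bis[(tert-butyldimethylsilyl)oxy]-3-(2-hydroxypropan-2-yl)-4a,5-dimethyloctahydronaphthalen-2(1H)-one
Product: 18 (1S,4aR,5R,6R,8aR)-1,6-dihydroxy-4a,5-dimethyl-3-(propan-2-ylidene)octahydronaphthalen-2(1H)-one, via triol 17 (not isolated)
Conditions: HCl (3 M in MeOH), 50 °C
Reagents that add atoms: none
Why: Acid-catalysed dehydration of the tertiary β-hydroxy ketone through its enol gives the conjugated tetrasubstituted enone, the thermodynamic alkene isomer, while acidic methanol cleaves both silyl ethers; no stereocentre is formed and the equatorial C1 hydroxyl is the stable epimer of the acyloin.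

**Step 9**
Reactants: 19 (S)-pent-1-yn-3-ol
Product: 21 (S)-4-hydroxyhex-2-ynoic acid, via dilithium alkynide alkoxide 20 (not isolated)
Conditions: n-BuLi (2.1 equiv), THF, −78 °C; CO2; 1 M aq HCl
Reagents that add atoms: carbon dioxide, O=C=O
Why: Double deprotonation gives the alkoxide acetylide, whose carbanion is carboxylated by CO2 (carboxylation of a lithium acetylide); the stereocentre is not involved and stays S.

**Step 10**
Reactants: 21 (S)-4-hydroxyhex-2-ynoic acid; 22 hex-2-ynoic acid
Product: 24 (S)-4-(hex-2-ynoyloxy)hex-2-ynoic acid, via hex-2-ynoyl chloride 23 (not isolated)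
Conditions: 22, 1-chloro-N,N,2-trimethylprop-1-en-1-amine (1.0 equiv), CH2Cl2, 0 °C; then 21, 35 °C
Reagents that add atoms: none
Why: The acid chloride, made under neutral conditions (Ghosez chlorination), acylates the secondary hydroxyl without base, conditions under which the free carboxylic acid is a poor nucleophile and any mixed anhydride is hydrolysed on work-up; the C–O bond at the stereocentre is not broken, so it stays S.

**Step 11**
Reactants: 18 (1S,4aR,5R,6R,8aR)-1,6-dihydroxy-4a,5-dimethyl-3-(propan-2-ylidene)octahydronaphthalen-2(1H)-one; 24 (S)-4-(hex-2-ynoyloxy)hex-2-ynoic acid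
Product: 25 (1R,2R,4aR,5S,8aR)-5-hydroxy-1,8a-dimethyl-6-oxo-7-(propan-2-ylidene)decahydronaphthalen-2-yl (4S)-4-(hex-2-ynoyloxy)hex-2-ynoate
Conditions: N,N'-dicyclohexylcarbodiimide, 4-(dimethylamino)pyridine (5 mol %), CH2Cl2, −20 → 0 °C
Reagents that add atoms: none
Why: Steglich esterification takes place at the equatorial ring A hydroxyl in preference to the acyloin hydroxyl, which is less nucleophilic (adjacent carbonyl, internal hydrogen bond) and crowded by the ring fusion; no bond to a stereocentre is broken.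

**Step 12**
Reactants: 25 (1R,2R,4aR,5S,8aR)-5-hydroxy-1,8a-dimethyl-6-oxo-7-(propan-2-ylidene)decahydronaphthalen-2-yl (4S)-4-(hex-2-ynoyloxy)hex-2-ynoate
Product: 26 (1R,2R,4aR,5S,8aR)-5-hydroxy-1,8a-dimethyl-6-oxo-7-(propan-2-ylidene)decahydronaphthalen-2-yl (2Z,4S)-4-[(2Z)-hex-2-enoyloxy]hex-2-enoate (CNP0170141.1)
Conditions: H2 (1 atm), Pd/CaCO3 poisoned with Pb(OAc)2, quinoline, EtOAc, 0 °C, stopped after 2 equiv H2
Reagents that add atoms: none
Why: Lindlar semi-hydrogenation delivers H2 syn to each conjugated alkyne and so gives both Z enoates, while the poisoned catalyst neither reduces the alkenes further nor touches the tetrasubstituted enone; no stereocentre is affected.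

**Compound list**
1 | pent-1-en-3-one | CCC(=O)C=C | starting material
2 | (Z)-triisopropyl(penta-1,3-dien-3-yloxy)silane | C=C/C(O[Si](C(C)C)(C(C)C)C(C)C)=C/C | intermediate
3 | ethyl buta-2,3-dienoate | C=C=CC(=O)OCC | starting material
4 | ethyl (1R,5R)-5-methyl-6-methylidene-4-[(triisopropylsilyl)oxy]cyclohex-3-ene-1-carboxylate | CC(C)[Si](C(C)C)(C(C)C)OC1=CC[C@@H](C(=O)OCC)C(=C)[C@H]1C | intermediate
5 | ethyl (1R,3R)-3-methyl-2-methylidene-4-oxocyclohexane-1-carboxylate | O=C1CC[C@@H](C(=O)OCC)C(=C)[C@H]1C | intermediate (not isolated)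
6 | (1R,2R,4R)-4-(hydroxymethyl)-2-methyl-3-methylidenecyclohexan-1-ol | O[C@@H]1CC[C@@H](CO)C(=C)[C@H]1C | intermediate
7 | (1R,3R,4R)-4-hydroxy-3-methyl-2-methylidenecyclohexane-1-carbaldehyde | O[C@@H]1CC[C@@H](C=O)C(=C)[C@H]1C | intermediate
8 | methoxyallene (1-methoxypropa-1,2-diene) | COC=C=C | starting material
9 | 1-lithio-1-methoxyallene | [Li]C(OC)=C=C | intermediate (not isolated)
10 | dilithium (1R,2R,4R)-4-[(1S)-2-methoxy-1-oxidobuta-2,3-dien-1-yl]-2-methyl-3-methylidenecyclohexan-1-olate | [Li+].[Li+].[O-][C@@H]1CC[C@@H]([C@H]([O-])C(OC)=C=C)C(=C)[C@H]1C | intermediate (not isolated)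
11 | bis(tert-butyldimethylsilyl) ether of (1S)-1-[(1R,3R,4R)-4-hydroxy-3-methyl-2-methylidenecyclohexyl]-2-methoxybuta-2,3-dien-1-ol | CC(C)(C)[Si](C)(C)O[C@@H]1CC[C@@H]([C@H](O[Si](C)(C)C(C)(C)C)C(OC)=C=C)C(=C)[C@H]1C | intermediate (not isolated)
12 | (1S)-1-[(tert-butyldimethylsilyl)oxy]-1-[(1R,3R,4R)-4-[(tert-butyldimethylsilyl)oxy]-3-methyl-2-methylidenecyclohexyl]but-3-en-2-one | CC(C)(C)[Si](C)(C)O[C@@H]1CC[C@@H]([C@H](O[Si](C)(C)C(C)(C)C)C(=O)C=C)C(=C)[C@H]1C | intermediate
13 | (1S,4aR,5R,6R,8aR)-1,6-bis[(tert-butyldimethylsilyl)oxy]-4a,5-dimethyloctahydronaphthalen-2(1H)-one | CC(C)(C)[Si](C)(C)O[C@@H]1CC[C@H]2[C@H](O[Si](C)(C)C(C)(C)C)C(=O)CC[C@]2(C)[C@H]1C | intermediate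
14 | acetone | CC(C)=O | starting material
15 | lithium (1S,4aR,5R,6R,8aR)-1,6-bis[(tert-butyldimethylsilyl)oxy]-4a,5-dimethyl-1,4,4a,5,6,7,8,8a-octahydronaphthalen-2-olate | [Li+].CC(C)(C)[Si](C)(C)O[C@@H]1CC[C@H]2[C@H](O[Si](C)(C)C(C)(C)C)C([O-])=CC[C@]2(C)[C@H]1C | intermediate (not isolated)
16 | (1S,4aR,5R,6R,8aR)-1,6-bis[(tert-butyldimethylsilyl)oxy]-3-(2-hydroxypropan-2-yl)-4a,5-dimethyloctahydronaphthalen-2(1H)-one, both C3 epimers | CC(C)(C)[Si](C)(C)O[C@@H]1CC[C@H]2[C@H](O[Si](C)(C)C(C)(C)C)C(=O)C(C(C)(C)O)C[C@]2(C)[C@H]1C | intermediate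
17 | (1S,4aR,5R,6R,8aR)-1,6-dihydroxy-3-(2-hydroxypropan-2-yl)-4a,5-dimethyloctahydronaphthalen-2(1H)-one, both C3 epimers | O[C@@H]1CC[C@H]2[C@H](O)C(=O)C(C(C)(C)O)C[C@]2(C)[C@H]1C | intermediate (not isolated)
18 | (1S,4aR,5R,6R,8aR)-1,6-dihydroxy-4a,5-dimethyl-3-(propan-2-ylidene)octahydronaphthalen-2(1H)-one | O[C@@H]1CC[C@H]2[C@H](O)C(=O)C(=C(C)C)C[C@]2(C)[C@H]1C | intermediate
19 | (S)-pent-1-yn-3-ol | O[C@H](C#C)CC | starting material
20 | dilithium (S)-pent-1-yn-1-id-3-olate | [Li+].[Li+].[O-][C@H](C#[C-])CC | intermediate (not isolated)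
21 | (S)-4-hydroxyhex-2-ynoic acid | O[C@H](C#CC(=O)O)CC | intermediate
22 | hex-2-ynoic acid | CCCC#CC(=O)O | starting material
23 | hex-2-ynoyl chloride | CCCC#CC(=O)Cl | intermediate (not isolated)
24 | (S)-4-(hex-2-ynoyloxy)hex-2-ynoic acid | CCCC#CC(=O)O[C@H](C#CC(=O)O)CC | intermediate
25 | (1R,2R,4aR,5S,8aR)-5-hydroxy-1,8a-dimethyl-6-oxo-7-(propan-2-ylidene)decahydronaphthalen-2-yl (4S)-4-(hex-2-ynoyloxy)hex-2-ynoate | CCCC#CC(=O)O[C@H](C#CC(=O)O[C@@H]1CC[C@H]2[C@H](O)C(=O)C(=C(C)C)C[C@]2(C)[C@H]1C)CC | intermediate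
26 | (1R,2R,4aR,5S,8aR)-5-hydroxy-1,8a-dimethyl-6-oxo-7-(propan-2-ylidene)decahydronaphthalen-2-yl (2Z,4S)-4-[(2Z)-hex-2-enoyloxy]hex-2-enoate | CCC/C=C\C(=O)O[C@H](/C=C\C(=O)O[C@@H]1CC[C@H]2[C@H](O)C(=O)C(=C(C)C)C[C@]2(C)[C@H]1C)CC | target

**Totals**
Total step count: 12. Longest linear sequence: 10 (steps 1–8, 11, 12).

**Three steps most likely to fail**

1. Step 2, because facial, endo and regiochemical control all depend on a catalytic cycloaddition of an allenic ester that has no direct precedent. The fallback sets out from 2 and comes back at 6, and puts the absolute configuration under auxiliary control. Buta-2,3-dienoic acid is coupled (pivaloyl chloride, Et3N; then the lithium salt of (R)-4-benzyl-1,3-oxazolidin-2-one) to (4R)-4-benzyl-3-(buta-2,3-dienoyl)-1,3-oxazolidin-2-one F1. Et2AlCl (1.4 equiv, CH2Cl2, −78 °C) chelates the imide, and 2 adds endo to the face away from the benzyl group to give imide adduct F2. Bu4NF/AcOH gives keto imide F3, and LiBH4 (THF, MeOH) reduces ketone and imide to diol 6 and releases the oxazolidinone.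

2. Step 6, because the enone may be reduced before it cyclises, the alkene may isomerise, or the cis ring fusion may compete. The fallback sets out from 12 and comes back at 13, and makes the same tertiary radical by reductive epoxide opening instead of hydrogen atom transfer. 3-Chloroperbenzoic acid (NaHCO3, CH2Cl2, 0 °C) epoxidises only the electron-rich exocyclic alkene to spiro-epoxide F4. Cp2TiCl (from Cp2TiCl2 and Mn powder, THF) opens the epoxide at the more substituted carbon, the radical closes 6-endo onto the enone, and work-up gives hydroxymethyl decalinone F5. 1,1'-Thiocarbonyldiimidazole gives imidazolyl thiocarbonate F6, and Bu3SnH with 2,2'-azobis(2-methylpropionitrile) in toluene at 110 °C (Barton–McCombie) converts the CH2O group into the methyl group of 13.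

3. Step 11, because it relies on the inherent difference in reactivity between the two secondary hydroxyls of 18. The fallback sets out from 16 and comes back at 25, and tells the hydroxyls apart by their silyl ethers. MsCl/Et3N then DBU dehydrates 16 with both silyl ethers in place to bis-silyl enone F7. Camphor-10-sulfonic acid in MeOH/CH2Cl2 at 0 °C removes the unhindered ring A silyl ether first and gives mono-silyl alcohol F8. Coupling with 24 (N,N'-dicyclohexylcarbodiimide, 4-(dimethylamino)pyridine) gives silyl ester F9, and HF·pyridine in THF frees the acyloin hydroxyl to give 25.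

**Further compounds**
F1 | step 2 | (4R)-4-benzyl-3-(buta-2,3-dienoyl)-1,3-oxazolidin-2-one | C=C=CC(=O)N1[C@H](Cc2ccccc2)COC1=O
F2 | step 2 | (4R)-4-benzyl-3-{[(1R,5R)-5-methyl-6-methylidene-4-[(triisopropylsilyl)oxy]cyclohex-3-en-1-yl]carbonyl}-1,3-oxazolidin-2-one | CC(C)[Si](C(C)C)(C(C)C)OC1=CC[C@@H](C(=O)N2[C@H](Cc3ccccc3)COC2=O)C(=C)[C@H]1C
F3 | step 2 | (4R)-4-benzyl-3-{[(1R,3R)-3-methyl-2-methylidene-4-oxocyclohexyl]carbonyl}-1,3-oxazolidin-2-one | O=C1CC[C@@H](C(=O)N2[C@H](Cc3ccccc3)COC2=O)C(=C)[C@H]1C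
F4 | step 6 | spiro-epoxide of 12 (oxirane in place of the exocyclic C=CH2, other centres as in 12, both epimers at the spiro carbon) | CC(C)(C)[Si](C)(C)O[C@@H]1CC[C@@H]([C@H](O[Si](C)(C)C(C)(C)C)C(=O)C=C)C2(CO2)[C@H]1C
F5 | step 6 | (1S,4aS,5R,6R,8aR)-1,6-bis[(tert-butyldimethylsilyl)oxy]-4a-(hydroxymethyl)-5-methyloctahydronaphthalen-2(1H)-one | CC(C)(C)[Si](C)(C)O[C@@H]1CC[C@H]2[C@H](O[Si](C)(C)C(C)(C)C)C(=O)CC[C@]2(CO)[C@H]1C
F6 | step 6 | O-(imidazol-1-ylthiocarbonyl) derivative of the primary alcohol of F5 (other centres unchanged) | CC(C)(C)[Si](C)(C)O[C@@H]1CC[C@H]2[C@H](O[Si](C)(C)C(C)(C)C)C(=O)CC[C@]2(COC(=S)n3ccnc3)[C@H]1C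
F7 | step 11 | (1S,4aR,5R,6R,8aR)-1,6-bis[(tert-butyldimethylsilyl)oxy]-4a,5-dimethyl-3-(propan-2-ylidene)octahydronaphthalen-2(1H)-one | CC(C)(C)[Si](C)(C)O[C@@H]1CC[C@H]2[C@H](O[Si](C)(C)C(C)(C)C)C(=O)C(=C(C)C)C[C@]2(C)[C@H]1C
F8 | step 11 | (1S,4aR,5R,6R,8aR)-1-[(tert-butyldimethylsilyl)oxy]-6-hydroxy-4a,5-dimethyl-3-(propan-2-ylidene)octahydronaphthalen-2(1H)-one | O[C@@H]1CC[C@H]2[C@H](O[Si](C)(C)C(C)(C)C)C(=O)C(=C(C)C)C[C@]2(C)[C@H]1C
F9 | step 11 | (1R,2R,4aR,5S,8aR)-5-[(tert-butyldimethylsilyl)oxy]-1,8a-dimethyl-6-oxo-7-(propan-2-ylidene)decahydronaphthalen-2-yl (4S)-4-(hex-2-ynoyloxy)hex-2-ynoate | CCCC#CC(=O)O[C@H](C#CC(=O)O[C@@H]1CC[C@H]2[C@H](O[Si](C)(C)C(C)(C)C)C(=O)C(=C(C)C)C[C@]2(C)[C@H]1C)CC
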